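I took the sum of starting material, target and isomer of the product to stay equal to the charge of starting material, so I booked the isomer as the gap of each row to the whole.

in all of them: starting material 0.15 M; gas 10 mM (held)

|  | second substrate | remark | time |
|---|---|---|---|
| Thursday's | 1 equiv (in portions, 2) | the very flask that is asked about, followed so far; portions every 2.0 min |  |
| Tuesday's | 0.50 equiv (in portions, 2) | run made earlier; portions every 2.0 min |  |
| flask | 1.00 equiv (in portions, 2) | the portions of second substrate follow each other after 2.0 min, the first at the start | 30 h |

| run | time / h | starting material / % | target / % |
|---|---|---|---|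
| Thursday's | 0.200 | 94.3 | 5.4 |
| Thursday's | 0.417 | 92.6 | 5.8 |
| Thursday's | 1.00 | 91.5 | 6.2 |
| Thursday's | 2.50 | 90.4 | 6.7 |
| Tuesday's | 1.50 | 90.8 | 5.9 |
| Tuesday's | 4.00 | 90.6 | 6.5 |
| Tuesday's | 8.00 | 90.0 | 6.3 |
| Tuesday's | 12.0 | 90.3 | 6.4 |

(scatter of a reading: 0.3 percentage points)

- at the start none of the gas is in solution
- the reaction counts as stopped when no species that holds the starting material changes by six tenths of a point or more over the second half of the time

- at 30 h, what has stopped the reaction, if anything has (forward and back rates have come level / all of the starting material has reacted / it is still moving)
- share of the starting material used up at 30 h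
- target at 30 h, in percent of the starting material charged
- isomer of the product at 30 h, in percent of the starting material charged

1. Opening entries: the last readings of Tuesday's run showed no drift beyond their scatter of 0.3 percentage points, so I took their means: starting material 90.3 %, target 6.40 %, and isomer of the product, by the gap, 3.30 %.

2. I kept 0.0709 as the plateau quotient, target per starting material on the plateau, a conditional equilibrium constant at held gas. Isomer of the product per target read 0.516.

3. In powers of ten, the logarithms were −1.15 and −0.288. Their sum, −1.44, put the isomer at 0.0365 per starting material. The books therefore held 1.11 parts for each part of starting material left.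

4. Thursday's flask had twice the second substrate at the same gas, yet at 2.50 h its starting material read 90.4 %, just 0.1 points above Tuesday's mean. I therefore carried the quotient over unchanged.

5. Closing the books for Thursday's flask, I expected level rates, conversion 9.70 %, target 6.39 % and isomer of the product 3.30 %.

6. The forecast differed from my reckoning: it read Tuesday's plateau as an equilibrium with second substrate in its expression, and its next step began “Applying this to 1.00 equiv”. It said: forward and back rates have come level, conversion 17 % (12.5 % to 19.5 %), target 11.2 % (8 % to 13 %), isomer of the product 5.8 % (4 % to 7.5 %).

7. Thursday's flask gave at 30 h: forward and back rates have come level, conversion 9.70 %, target 6.37 %, isomer of the product 3.33 %. Its conversion lay 7.3 points below the forecast.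

    second substrate + partner ⇌ second product (K = 38.0 L mol⁻¹, k = 0.382 L mol⁻¹ min⁻¹)
    target ⇌ isomer of the product (K = 0.523, k = 0.0216 min⁻¹)
    gas ⇌ partner, rate k3*(csat - [partner]) (kL = 0.456 min⁻¹)
    starting material + partner ⇌ target (K = 7.05 L mol⁻¹, k = 2.80 L mol⁻¹ min⁻¹)

The plateau quotient times the starting material left in Thursday's flask gave 6.40 % of target, where the flask held 6.37 %, with partner at 0.0100 M. I then took the neighbour charged with 0.037 M of starting material, a quarter of that charge, at the same equivalents. Its 90.3 % of starting material, multiplied by the quotient, gave 6.40 % of target, and by the quotient and the isomer ratio gave 3.30 % of isomer of the product. The neighbour stood at 6.37 % of target and 3.33 % of isomer of the product, with conversion 9.70 % and partner at 0.0100 M at 30.0 h.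

All runs come from a simulation from invented constants.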